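The oxolane is disconnected at the C3–C4 bond (as C3=C4) and at the bond between butanoate C1 and C2 (as a terminal C=CH2). Oxolane C5, C4 and the three chain methylenes form an unbroken five-carbon string attached to O1. This string is a masked cyclopent-2-enyl ether, while C2 and C3 are a vinyl carbinol. One ruthenium-catalysed ring-rearrangement metathesis opens the carbocycle, closes the 2,5-dihydrofuran and releases a butenyl chain, carrying both preset ether stereocentres into the trans ring. The precursor is the bis-allylic ether of (1R)-cyclopent-2-enol and (2S)-1-silyloxybut-3-en-2-ol. Chain oxidation, alkyne homologation and a final Sonogashira coupling with a separately made iodo-bromo-triene complete the target.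

Key step: step 5

Assumption: with cycloalkenyl esters, the (R,R) form of the ligand family used in step 4 gives (S) products when the nucleophile ranks highest at the new centre, so the (S,S) ligand is assigned for the (1R) ether; both antipodes are catalogue items, so a ligand swap would correct a wrong assignment.
Remark: the arm must hold four methylenes between its E-alkene and the Z,Z-diene, which a C7 alkynol plus a C3 enal provide; (S)-but-3-ene-1,2-diol, hept-6-yn-1-ol and ethyl (Z)-3-bromoacrylate are taken as catalogue compounds.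

Step 1
Reactants: 1 cyclopent-2-en-1-one
Product: 2 (±)-cyclopent-2-en-1-ol
Conditions: NaBH4, CeCl3·7H2O, MeOH, 0 °C
Reagents that add atoms: none
Why: In the Luche reduction the cerium-activated, methanol-modified borohydride acts as a hard hydride and attacks only the carbonyl carbon (1,2-addition), and the racemic outcome is harmless because this centre is erased and reset in step 4.

Step 2
Reactants: 2 (±)-cyclopent-2-en-1-ol
Product: 3 (±)-cyclopent-2-en-1-yl acetate
Conditions: Ac2O, Et3N, DMAP (cat.), CH2Cl2, 0 °C to rt
Reagents that add atoms: acetic anhydride, CC(=O)OC(C)=O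
Why: DMAP-catalysed acylation of a secondary allylic alcohol is routine and installs the leaving group needed for ionisation by zerovalent palladium.

Step 3
Reactants: 4 (2S)-but-3-ene-1,2-diol
Product: 5 (2S)-1-{[tert-butyl(diphenyl)silyl]oxy}but-3-en-2-ol
Conditions: TBDPSCl, imidazole, CH2Cl2, 0 °C
Reagents that add atoms: tert-butyl(chloro)diphenylsilane (TBDPSCl), CC(C)(C)[Si](Cl)(c1ccccc1)c1ccccc1
Why: Silylation with the bulky chlorosilane should favour the primary over the secondary allylic hydroxyl on steric grounds, and the stereocentre bought with 4 is not involved.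

Step 4
Reactants: 5 (2S)-1-{[tert-butyl(diphenyl)silyl]oxy}but-3-en-2-ol; 3 (±)-cyclopent-2-en-1-yl acetate
Product: 7 tert-butyl{[(2S)-2-[(1R)-cyclopent-2-en-1-yloxy]but-3-en-1-yl]oxy}diphenylsilane, via zinc bis-alkoxide 6 (not isolated)
Conditions: Et2Zn (0.5 equiv), THF, 0 °C to rt; then 3, Pd(OAc)2 (5 mol %), (S,S)-DACH-phenyl ligand = N,N'-[(1S,2S)-cyclohexane-1,2-diyl]bis[2-(diphenylphosphanyl)benzamide] (7.5 mol %), THF, rt
Reagents that add atoms: diethylzinc, CC[Zn]CC (supplies only the zinc of 6; nothing from it stays in 7)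
Why: In this Tsuji–Trost allylic etherification with a zinc alkoxide as soft oxygen nucleophile, both enantiomers of 3 ionise to the same meso η3-cyclopentenyl palladium cation, the chiral pocket of the (S,S) ligand steers the alkoxide to one of the two enantiotopic termini and so sets the new (1R) centre under catalyst control, and the (2S) carbinol carbon of 5 only lends its oxygen and keeps its configuration.

Step 5
Reactants: 7 tert-butyl{[(2S)-2-[(1R)-cyclopent-2-en-1-yloxy]but-3-en-1-yl]oxy}diphenylsilane
Product: 8 tert-butyl{[(2S,5R)-5-(but-3-en-1-yl)-2,5-dihydrofuran-2-yl]methoxy}diphenylsilane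
Conditions: second-generation Grubbs catalyst (H2IMes)(PCy3)Cl2Ru=CHPh (5 mol %), ethylene (1 atm), CH2Cl2 (0.01 M), rt to 40 °C; ethyl vinyl ether quench
Reagents that add atoms: none
Why: This is a ring-rearrangement metathesis, the tandem ring-opening/ring-closing variant of olefin metathesis that is established for cycloalkenyl allyl ethers and amines. A ruthenium carbene generated at the vinyl terminus of 7 (or a Ru=CH2 species fed by ethylene) engages the ring alkene in a metallacyclobutane, whose fragmentation severs the C2=C3 bond of the cyclopentene. The new ring is closed in the ring-closing-metathesis mode as a five-membered 2,5-dihydrofuran by union of the former vinyl CH with cyclopentene C2 (new C3=C4), and the far end of the severed ring, cyclopentene C3, picks up a CH2 unit to become the terminal alkene of the butenyl chain. No stereocentre is created, because the two oxygen-bearing sp3 carbons never bond to ruthenium, so (2S) and (1R) in 7 translate directly into the trans (2S,5R) array of 8. The step must favour the monomeric five-membered O-heterocycle over return to the carbocycle, over a seven-membered ether and over oligomers. This is secured by the diallyl-ether spacing of the two alkenes across oxygen, by loss of cyclopentene strain, by high dilution and by the ethylene atmosphere, which keeps every undesired cross-product reversible.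

Step 6
Reactants: 8 tert-butyl{[(2S,5R)-5-(but-3-en-1-yl)-2,5-dihydrofuran-2-yl]methoxy}diphenylsilane
Product: 10 4-[(2R,5S)-5-({[tert-butyl(diphenyl)silyl]oxy}methyl)-2,5-dihydrofuran-2-yl]butan-1-ol, via B-alkyl-9-BBN adduct 9 (not isolated)
Conditions: 9-BBN, THF, 0 °C to rt; then NaOH aq., H2O2, 0 °C
Reagents that add atoms: hydrogen peroxide, OO; 9-BBN, C1CC2CCCC(C1)B2 (boron unit of 9 only)
Why: In this Brown hydroboration–oxidation 9-BBN should add anti-Markovnikov to the unhindered monosubstituted alkene far faster than to the flanked, oxygen-deactivated ring alkene, and alkaline peroxide replaces boron by hydroxyl without touching the silyl ether or the stereocentres.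

Step 7
Reactants: 10 4-[(2R,5S)-5-({[tert-butyl(diphenyl)silyl]oxy}methyl)-2,5-dihydrofuran-2-yl]butan-1-ol
Product: 11 4-[(2R,5S)-5-({[tert-butyl(diphenyl)silyl]oxy}methyl)oxolan-2-yl]butan-1-ol
Conditions: H2 (1 atm), PtO2 (cat.), EtOAc, rt
Reagents that add atoms: none
Why: Heterogeneous catalytic hydrogenation of a cis-disubstituted ring alkene is fast, and platinum is preferred to palladium because it has little tendency to migrate the double bond or to cleave allylic carbon–oxygen bonds, so both ring stereocentres should be retained.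

Step 8
Reactants: 11 4-[(2R,5S)-5-({[tert-butyl(diphenyl)silyl]oxy}methyl)oxolan-2-yl]butan-1-ol
Product: 13 4-[(2R,5S)-5-({[tert-butyl(diphenyl)silyl]oxy}methyl)oxolan-2-yl]butanoic acid, via aldehyde 12 (not isolated)
Conditions: TEMPO (cat.), PhI(OAc)2, MeCN–H2O, rt
Reagents that add atoms: water, O
Why: Oxoammonium (TEMPO) oxidation with PhI(OAc)2 as terminal oxidant in aqueous acetonitrile takes a primary alcohol through the aldehyde hydrate to the acid under nearly neutral conditions that leave the ether, the silyl ether and the stereocentres alone.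

Step 9
Reactants: 13 4-[(2R,5S)-5-({[tert-butyl(diphenyl)silyl]oxy}methyl)oxolan-2-yl]butanoic acid
Product: 15 methyl 4-[(2R,5S)-5-(hydroxymethyl)oxolan-2-yl]butanoate, via silylated methyl ester 14 (not isolated)
Conditions: HCl (about 3 % in MeOH), rt
Reagents that add atoms: methanol, CO
Why: Fischer esterification is quick in methanolic HCl and the same medium is a documented reagent for solvolysis of primary tert-butyldiphenylsilyl ethers, so two routine operations are merged on a substrate that holds no other acid-labile group.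

Step 10
Reactants: 15 methyl 4-[(2R,5S)-5-(hydroxymethyl)oxolan-2-yl]butanoate
Product: 16 methyl 4-[(2R,5S)-5-formyloxolan-2-yl]butanoate
Conditions: Dess–Martin periodinane, CH2Cl2, 0 °C to rt
Reagents that add atoms: none
Why: The Dess–Martin oxidation stops at the aldehyde under mild, non-basic conditions, which protects the epimerisable α-alkoxy centre.

Step 11
Reactants: 16 methyl 4-[(2R,5S)-5-formyloxolan-2-yl]butanoate
Product: 17 methyl 4-[(2R,5S)-5-ethynyloxolan-2-yl]butanoate
Conditions: dimethyl (1-diazo-2-oxopropyl)phosphonate, K2CO3, MeOH, 0 °C to rt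
Reagents that add atoms: Ohira–Bestmann reagent, dimethyl (1-diazo-2-oxopropyl)phosphonate, CC(=O)C(=[N+]=[N-])P(=O)(OC)OC
Why: In the Seyferth–Gilbert homologation (Ohira–Bestmann variant) methanolysis frees the diazomethylphosphonate anion, which adds to the aldehyde and, after loss of phosphate and N2 and a 1,2-hydrogen shift, gives the terminal alkyne under base mild enough for α-alkoxy aldehydes, while methanol is degenerate toward the methyl ester.

Step 12
Reactants: 18 hept-6-yn-1-ol
Product: 20 (6E)-7-iodohept-6-en-1-ol, via bis-zirconocene adduct 19 (not isolated)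
Conditions: Cp2Zr(H)Cl (2.2 equiv), THF, rt, dark; then I2, 0 °C
Reagents that add atoms: iodine, [I][I]; Cp2Zr(H)Cl, [H][Zr](Cl)(C1C=CC=C1)C1C=CC=C1 (zirconium units of 19 only)
Why: In this hydrozirconation–iodinolysis the first equivalent of Cp2Zr(H)Cl is consumed by the hydroxyl group, the second adds syn with zirconium at the terminal carbon, and iodine cleaves the carbon–zirconium bond with retention, which fixes the E-iodoalkene.

Step 13
Reactants: 20 (6E)-7-iodohept-6-en-1-ol
Product: 21 (1E)-1,7-diiodohept-1-ene
Conditions: I2, PPh3, imidazole, CH2Cl2, 0 °C to rt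
Reagents that add atoms: iodine, [I][I]
Why: The Appel reaction is an SN2 displacement of the alkoxyphosphonium ion by iodide at a primary carbon, and the alkenyl iodide is inert to it.

Step 14
Reactants: 21 (1E)-1,7-diiodohept-1-ene
Product: 22 [(6E)-7-iodohept-6-en-1-yl]triphenylphosphonium iodide
Conditions: PPh3, MeCN, reflux
Reagents that add atoms: triphenylphosphine, c1ccc(cc1)P(c1ccccc1)c1ccccc1
Why: SN2 quaternisation of triphenylphosphine takes place only at the primary alkyl iodide, because an sp2 carbon–iodine bond does not react without a metal catalyst.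

Step 15
Reactants: 23 ethyl (2Z)-3-bromoprop-2-enoate
Product: 25 (2Z)-3-bromoprop-2-enal, via aluminium hemiacetal 24 (not isolated)
Conditions: iBu2AlH (1.05 equiv), CH2Cl2, −78 °C; MeOH, then cold aq. potassium sodium tartrate; dried solution used at once
Reagents that add atoms: iBu2AlH, CC(C)C[AlH]CC(C)C (aluminium unit of 24 only)
Why: In this partial ester reduction the tetrahedral aluminium hemiacetal persists at −78 °C and releases the aldehyde only on cold quench, so over-reduction is avoided and the Z geometry bought with 23 should survive if the enal is kept cold, acid-free and used immediately.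

Step 16
Reactants: 22 [(6E)-7-iodohept-6-en-1-yl]triphenylphosphonium iodide; 25 (2Z)-3-bromoprop-2-enal
Product: 27 (1Z,3Z,9E)-1-bromo-10-iododeca-1,3,9-triene, via phosphonium ylide 26 (not isolated)
Conditions: NaN(SiMe3)2 (1.0 equiv), THF, −78 to 0 °C; then 25, −78 to −20 °C
Reagents that add atoms: none
Why: The Wittig olefination of a non-stabilised ylide under lithium-free conditions runs through the kinetically favoured cis-oxaphosphetane and sets the new C3=C4 alkene of 27 as Z, the Z-bromoalkene comes unchanged from 25, and the E-iodoalkene has no anti-periplanar hydrogen for base-induced elimination.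

Step 17
Reactants: 17 methyl 4-[(2R,5S)-5-ethynyloxolan-2-yl]butanoate; 27 (1Z,3Z,9E)-1-bromo-10-iododeca-1,3,9-triene
Product: 28 methyl 4-{(2R,5S)-5-[(3E,9Z,11Z)-12-bromododeca-3,9,11-trien-1-yn-1-yl]oxolan-2-yl}butanoate
Conditions: Pd(PPh3)4 (5 mol %), CuI (10 mol %), Et3N, THF, degassed, dark, 0 °C to rt
Reagents that add atoms: none
Why: In the Sonogashira coupling, oxidative addition of zerovalent palladium to the alkenyl carbon–iodine bond is much faster than to the alkenyl carbon–bromine bond at or below room temperature and proceeds with retention, so the E-enyne should form while the Z,Z-bromodiene, the ester and both ring stereocentres stay untouched.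

Compound list
1 | cyclopent-2-en-1-one | O=C1C=CCC1 | starting material
2 | (±)-cyclopent-2-en-1-ol | OC1C=CCC1 | intermediate
3 | (±)-cyclopent-2-en-1-yl acetate | CC(=O)OC1C=CCC1 | intermediate
4 | (2S)-but-3-ene-1,2-diol | C=C[C@@H](CO)O | starting material
5 | (2S)-1-{[tert-butyl(diphenyl)silyl]oxy}but-3-en-2-ol | C=C[C@@H](CO[Si](c1ccccc1)(c1ccccc1)C(C)(C)C)O | intermediate
6 | zinc bis[(2S)-1-{[tert-butyl(diphenyl)silyl]oxy}but-3-en-2-olate], formed in the flask | C=C[C@@H](CO[Si](c1ccccc1)(c1ccccc1)C(C)(C)C)O[Zn]O[C@@H](C=C)CO[Si](c1ccccc1)(c1ccccc1)C(C)(C)C | intermediate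
7 | tert-butyl{[(2S)-2-[(1R)-cyclopent-2-en-1-yloxy]but-3-en-1-yl]oxy}diphenylsilane | C=C[C@@H](CO[Si](c1ccccc1)(c1ccccc1)C(C)(C)C)O[C@H]1C=CCC1 | intermediate
8 | tert-butyl{[(2S,5R)-5-(but-3-en-1-yl)-2,5-dihydrofuran-2-yl]methoxy}diphenylsilane | C=CCC[C@@H]1C=C[C@@H](CO[Si](c2ccccc2)(c2ccccc2)C(C)(C)C)O1 | intermediate
9 | 9-{4-[(2R,5S)-5-({[tert-butyl(diphenyl)silyl]oxy}methyl)-2,5-dihydrofuran-2-yl]butyl}-9-borabicyclo[3.3.1]nonane, formed in the flask | C1CC2CCCC(C1)B2CCCC[C@@H]1C=C[C@@H](CO[Si](c2ccccc2)(c2ccccc2)C(C)(C)C)O1 | intermediate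
10 | 4-[(2R,5S)-5-({[tert-butyl(diphenyl)silyl]oxy}methyl)-2,5-dihydrofuran-2-yl]butan-1-ol | OCCCC[C@@H]1C=C[C@@H](CO[Si](c2ccccc2)(c2ccccc2)C(C)(C)C)O1 | intermediate
11 | 4-[(2R,5S)-5-({[tert-butyl(diphenyl)silyl]oxy}methyl)oxolan-2-yl]butan-1-ol | OCCCC[C@@H]1CC[C@@H](CO[Si](c2ccccc2)(c2ccccc2)C(C)(C)C)O1 | intermediate
12 | 4-[(2R,5S)-5-({[tert-butyl(diphenyl)silyl]oxy}methyl)oxolan-2-yl]butanal, formed in the flask | O=CCCC[C@@H]1CC[C@@H](CO[Si](c2ccccc2)(c2ccccc2)C(C)(C)C)O1 | intermediate
13 | 4-[(2R,5S)-5-({[tert-butyl(diphenyl)silyl]oxy}methyl)oxolan-2-yl]butanoic acid | OC(=O)CCC[C@@H]1CC[C@@H](CO[Si](c2ccccc2)(c2ccccc2)C(C)(C)C)O1 | intermediate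
14 | methyl 4-[(2R,5S)-5-({[tert-butyl(diphenyl)silyl]oxy}methyl)oxolan-2-yl]butanoate, formed in the flask | COC(=O)CCC[C@@H]1CC[C@@H](CO[Si](c2ccccc2)(c2ccccc2)C(C)(C)C)O1 | intermediate
15 | methyl 4-[(2R,5S)-5-(hydroxymethyl)oxolan-2-yl]butanoate | COC(=O)CCC[C@@H]1CC[C@@H](CO)O1 | intermediate
16 | methyl 4-[(2R,5S)-5-formyloxolan-2-yl]butanoate | COC(=O)CCC[C@@H]1CC[C@@H](C=O)O1 | intermediate
17 | methyl 4-[(2R,5S)-5-ethynyloxolan-2-yl]butanoate | COC(=O)CCC[C@@H]1CC[C@@H](C#C)O1 | intermediate
18 | hept-6-yn-1-ol | C#CCCCCCO | starting material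
19 | (E)-alkenylzirconocene chloride bearing an O-zirconocene chloride alkoxide, formed in the flask (Cp drawn as sigma-bound C5H5) | Cl[Zr](C1C=CC=C1)(C1C=CC=C1)OCCCCC/C=C/[Zr](Cl)(C1C=CC=C1)C1C=CC=C1 | intermediate
20 | (6E)-7-iodohept-6-en-1-ol | OCCCCC/C=C/I | intermediate
21 | (1E)-1,7-diiodohept-1-ene | ICCCCC/C=C/I | intermediate
22 | [(6E)-7-iodohept-6-en-1-yl]triphenylphosphonium iodide | [I-].I/C=C/CCCCC[P+](c1ccccc1)(c1ccccc1)c1ccccc1 | intermediate
23 | ethyl (2Z)-3-bromoprop-2-enoate | CCOC(=O)/C=C\Br | starting material
24 | diisobutylaluminium hemiacetal of 23, formed in the flask | CCOC(O[Al](CC(C)C)CC(C)C)/C=C\Br | intermediate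
25 | (2Z)-3-bromoprop-2-enal | O=C/C=C\Br | intermediate
26 | [(6E)-7-iodohept-6-en-1-ylidene]triphenylphosphorane, formed in the flask | I/C=C/CCCCC=P(c1ccccc1)(c1ccccc1)c1ccccc1 | intermediate
27 | (1Z,3Z,9E)-1-bromo-10-iododeca-1,3,9-triene | I/C=C/CCCC/C=C\C=C/Br | intermediate
28 | methyl 4-{(2R,5S)-5-[(3E,9Z,11Z)-12-bromododeca-3,9,11-trien-1-yn-1-yl]oxolan-2-yl}butanoate | COC(=O)CCC[C@@H]1CC[C@@H](C#C/C=C/CCCC/C=C\C=C/Br)O1 | target

Total step count: 17.
Longest linear sequence: 11 steps (1, 2, 4, 5, 6, 7, 8, 9, 10, 11, 17).

Steps most likely to fail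

1. Step 5.
- **What may go wrong:** The exchange may settle at an unfavourable balance between carbocycle and O-heterocycle. Alternatively, the ring alkene and the liberated terminal alkene may be drawn into ring-opening oligomerisation and cross-metathesis before the hindered vinyl group is engaged.
- **Fallback (from 5, back at 14):** The isomerisation is replaced by an ordinary, ethylene-releasing ring closure of an acyclic diene that already carries the finished ester chain and cannot revert to a carbocycle. Cross-metathesis of commercial methyl hex-5-enoate with excess allyl methyl carbonate (second-generation Grubbs catalyst) should give methyl (5E)-7-[(methoxycarbonyl)oxy]hept-5-enoate F1. The zinc alkoxide 6 made from 5 would then be allylated by F1 at the branched position under [Ir(cod)Cl]2 and a chiral phosphoramidite ligand, whose enantiomer is chosen for the 5R product. This gives methyl (5R)-5-{[(2S)-1-{[tert-butyl(diphenyl)silyl]oxy}but-3-en-2-yl]oxy}hept-6-enoate F2. Ring-closing metathesis of its two vinyl groups should give methyl 4-[(2R,5S)-5-({[tert-butyl(diphenyl)silyl]oxy}methyl)-2,5-dihydrofuran-2-yl]butanoate F3. Hydrogenation over PtO2 gives 14, which is carried on under the conditions of step 9.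

2. Step 4.
- **What may go wrong:** Discrimination between the two termini of the allyl complex may be poor if the hindered chiral alkoxide is mismatched with the ligand. Attack may also be so sluggish that acetate returns and the catalyst decays.
- **Fallback (from 5 and 3, back at 8):** Catalyst control is given up in favour of separating diastereomers, which is possible because 5 is a single enantiomer. The same zinc alkoxide would be allylated with Pd(OAc)2 and the achiral ligand 2-(di-tert-butylphosphino)biphenyl. This gives 7 together with its epimer tert-butyl{[(2S)-2-[(1S)-cyclopent-2-en-1-yloxy]but-3-en-1-yl]oxy}diphenylsilane F4. The pair is submitted to step 5, where the epimer becomes the cis compound tert-butyl{[(2S,5S)-5-(but-3-en-1-yl)-2,5-dihydrofuran-2-yl]methoxy}diphenylsilane F5. The rigid cis and trans dihydrofurans should be separable on silica gel, and pure 8 continues.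

3. Step 16.
- **What may go wrong:** The β-bromoenal may isomerise from Z to E before or during the olefination, the ylide may undergo conjugate addition–elimination at its β-carbon, or the Z-selectivity at the new alkene may erode.
- **Fallback (from 20, back at 27):** The diene is built from the other end by two separate Z-selective olefinations, so no β-haloenal is needed. Dess–Martin oxidation of 20 should give (6E)-7-iodohept-6-enal F6. Still–Gennari olefination with (CF3CH2O)2P(O)CH2CO2Me, KN(SiMe3)2 and 18-crown-6 in THF at −78 °C should give methyl (2Z,8E)-9-iodonona-2,8-dienoate F7. Reduction with iBu2AlH gives (2Z,8E)-9-iodonona-2,8-dien-1-ol F8, and MnO2 gives (2Z,8E)-9-iodonona-2,8-dienal F9. A Z-selective Wittig bromomethylenation, using the ylide from (bromomethyl)triphenylphosphonium bromide and KOtBu at −78 °C, then gives 27.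

Further compounds
F1 | step 5 | methyl (5E)-7-[(methoxycarbonyl)oxy]hept-5-enoate | COC(=O)CCC/C=C/COC(=O)OC
F2 | step 5 | methyl (5R)-5-{[(2S)-1-{[tert-butyl(diphenyl)silyl]oxy}but-3-en-2-yl]oxy}hept-6-enoate | C=C[C@@H](CO[Si](c1ccccc1)(c1ccccc1)C(C)(C)C)O[C@@H](C=C)CCCC(=O)OC
F3 | step 5 | methyl 4-[(2R,5S)-5-({[tert-butyl(diphenyl)silyl]oxy}methyl)-2,5-dihydrofuran-2-yl]butanoate | COC(=O)CCC[C@@H]1C=C[C@@H](CO[Si](c2ccccc2)(c2ccccc2)C(C)(C)C)O1
F4 | step 4 | tert-butyl{[(2S)-2-[(1S)-cyclopent-2-en-1-yloxy]but-3-en-1-yl]oxy}diphenylsilane | C=C[C@@H](CO[Si](c1ccccc1)(c1ccccc1)C(C)(C)C)O[C@@H]1C=CCC1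
F5 | step 4 | tert-butyl{[(2S,5S)-5-(but-3-en-1-yl)-2,5-dihydrofuran-2-yl]methoxy}diphenylsilane | C=CCC[C@H]1C=C[C@@H](CO[Si](c2ccccc2)(c2ccccc2)C(C)(C)C)O1
F6 | step 16 | (6E)-7-iodohept-6-enal | O=CCCCC/C=C/I
F7 | step 16 | methyl (2Z,8E)-9-iodonona-2,8-dienoate | COC(=O)/C=C\CCCC/C=C/I
F8 | step 16 | (2Z,8E)-9-iodonona-2,8-dien-1-ol | OC/C=C\CCCC/C=C/I
F9 | step 16 | (2Z,8E)-9-iodonona-2,8-dienal | O=C/C=C\CCCC/C=C/I
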